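The cyclohexenone is disconnected at C1–C6 (C1 = alkene carbon bearing C7H2OH, C2 = ketone, C3 = hydroxytiglate carbon, C4 = isopropyl carbon, C5 = angelate carbon, C6 = alkene CH). The all-cis C3/C4/C5 triad is the C4/C3/C2 array of a 3-deoxy-3-C-isopropyl-D-allopyranoside, and C2, C1, C6 are its C5, C6, C1. A mercury(II)-catalysed Ferrier carbocyclisation of the 6-deoxyhex-5-enopyranoside closes the six-membered carbocycle and forms that bond in one operation. The precursor is the methyl β-glycoside that already carries the angelate on O2 and the silyl-protected hydroxytiglate on O4, so only dehydration, hydroxymethylation and desilylation follow.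

Key step: step 13

Remark (numbering): compounds 1–20 carry sugar locants; names of 21–25 use cyclohexanone locants (ketone = C1); "C1–C7" in the Why lines of steps 14–16 means the numbering of the first paragraph.
Remark (assumption on the spectator anomeric centre): the glycoside is drawn β, because an α-methoxy group would be 1,3-diaxial to the axial C3 isopropyl group; the centre is destroyed in step 13, so any α-anomer converges.
Remark (design): O2 and O4 are told apart by a temporary 4,6-O-benzylidene acetal and both final acyl groups are put on the robust pyranoside, so no hindered acylation and no removal of a secondary silyl ether beside primary ones is needed after the carbocyclisation.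
Abbreviations: angeloyl = (Z)-2-methylbut-2-enoyl; TBS = tert-butyldimethylsilyl. Compounds 1, 3, 10, 15 and 16 are catalogue materials.

Step 1
Reactants: 1 1,2:5,6-di-O-isopropylidene-α-D-glucofuranose
Product: 2 1,2:5,6-di-O-isopropylidene-α-D-ribo-hexofuranos-3-ulose
Conditions: DMSO, Ac2O, rt
Reagents that add atoms: none
Why: Albright–Goldman (activated DMSO) oxidation of the only free, secondary hydroxyl should give the 3-ketone without touching the two acetonides, and no stereocentre is formed.

Step 2
Reactants: 2 1,2:5,6-di-O-isopropylidene-α-D-ribo-hexofuranos-3-ulose; 3 isopropenylmagnesium bromide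
Product: 4 3-C-isopropenyl-1,2:5,6-di-O-isopropylidene-α-D-allofuranose
Conditions: THF, −78 to 0 °C; then H2O
Reagents that add atoms: none
Why: Grignard 1,2-addition should occur on the convex β (exo) face of the cis-fused bicycle, away from the 1,2-acetonide, so the new tertiary centre C3 carries the isopropenyl group β and the hydroxyl α (D-allo).

Step 3
Reactants: 4 3-C-isopropenyl-1,2:5,6-di-O-isopropylidene-α-D-allofuranose
Product: 5 3-C-isopropyl-1,2:5,6-di-O-isopropylidene-α-D-allofuranose
Conditions: H2 (1 atm), 10% Pd/C, EtOAc, rt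
Reagents that add atoms: none
Why: Heterogeneous catalytic hydrogenation saturates the 1,1-disubstituted alkene while the acetonides and the tertiary alcohol are inert, and no stereocentre is created or changed.

Step 4
Reactants: 5 3-C-isopropyl-1,2:5,6-di-O-isopropylidene-α-D-allofuranose
Product: 7 3-deoxy-3-C-isopropyl-1,2:5,6-di-O-isopropylidene-α-D-allofuranose, via tertiary methyl oxalate 6 (not isolated)
Conditions: n-BuLi, THF, −78 °C; ClCOCO2Me; then Bu3SnH, AIBN (cat.), toluene, 110 °C
Reagents that add atoms: none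
Why: Barton–McCombie-type radical deoxygenation through the tertiary methyl oxalate gives the planar C3 radical, which should take hydrogen from the stannane on the exo (β) face, as reagents generally do at C3 of this bicycle, leaving the isopropyl group α and cis to O2 (D-allo).

Step 5
Reactants: 7 3-deoxy-3-C-isopropyl-1,2:5,6-di-O-isopropylidene-α-D-allofuranose
Product: 9 methyl 4,6-O-benzylidene-3-deoxy-3-C-isopropyl-β-D-allopyranoside, via methyl β-pyranoside triol 8 (not isolated)
Conditions: Dowex 50 (H+), MeOH, reflux; filter, concentrate; then PhCH(OMe)2, CSA (cat.), MeCN, 50 °C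
Reagents that add atoms: methanol CO; benzaldehyde dimethyl acetal COC(OC)c1ccccc1
Why: Fischer glycosidation under equilibrium should favour the pyranoside with equatorial (β) methoxyl, since the α-anomer would place it 1,3-diaxial to the C3 isopropyl group, and thermodynamic acetalisation then ties O4 and O6 into the trans-fused 1,3-dioxane with equatorial phenyl (R acetal carbon), leaving O2–H as the only free hydroxyl.

Step 6
Reactants: 9 methyl 4,6-O-benzylidene-3-deoxy-3-C-isopropyl-β-D-allopyranoside; 10 angelic acid
Product: 11 methyl 2-O-angeloyl-4,6-O-benzylidene-3-deoxy-3-C-isopropyl-β-D-allopyranoside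
Conditions: 10, 2,4,6-Cl3C6H2COCl, Et3N, toluene, rt; then 9, 75 °C
Reagents that add atoms: none
Why: Yamaguchi mixed-anhydride esterification run without a nucleophilic catalyst is the established way to transfer an angeloyl group without Z-to-E isomerisation, and here it meets a single free hydroxyl on a substrate that tolerates heating.

Step 7
Reactants: 11 methyl 2-O-angeloyl-4,6-O-benzylidene-3-deoxy-3-C-isopropyl-β-D-allopyranoside
Product: 12 methyl 2-O-angeloyl-3-deoxy-3-C-isopropyl-β-D-allopyranoside
Conditions: AcOH/H2O (4:1), 60 °C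
Reagents that add atoms: none
Why: Mild acid hydrolysis of the benzylidene acetal should spare the methyl glycoside and the angelate, and the ester cannot migrate because C3 bears no oxygen and O4 is 1,3-diequatorial to O2 and out of reach.

Step 8
Reactants: 12 methyl 2-O-angeloyl-3-deoxy-3-C-isopropyl-β-D-allopyranoside
Product: 13 methyl 2-O-angeloyl-3,6-dideoxy-6-iodo-3-C-isopropyl-β-D-allopyranoside
Conditions: I2, PPh3, imidazole, THF, 0 °C to rt
Reagents that add atoms: iodine II
Why: Appel-type iodination (PPh3/I2/imidazole) is selective for the primary hydroxyl over the hindered secondary C4 hydroxyl and runs under conditions that leave the conjugated ester alone.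

Step 9
Reactants: 13 methyl 2-O-angeloyl-3,6-dideoxy-6-iodo-3-C-isopropyl-β-D-allopyranoside
Product: 14 methyl 2-O-angeloyl-3,6-dideoxy-3-C-isopropyl-β-D-ribo-hex-5-enopyranoside
Conditions: AgF, pyridine, rt, dark
Reagents that add atoms: none
Why: Silver(I)-assisted E2 dehydroiodination of 6-iodo pyranosides in pyridine is the classical route to the exocyclic enol ether, is mild enough for esters, and cannot give a 3,6-anhydride here because O3 is absent.

Step 10
Reactants: 15 (tert-butyldimethylsilyloxy)acetaldehyde; 16 ethyl 2-(triphenylphosphoranylidene)propanoate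
Product: 17 ethyl (E)-4-(tert-butyldimethylsilyloxy)-2-methylbut-2-enoate
Conditions: CH2Cl2, rt
Reagents that add atoms: none
Why: Wittig olefination with the α-methyl stabilised ylide should give the trisubstituted enoate with E geometry, the usual outcome for stabilised ylides and aldehydes.

Step 11
Reactants: 17 ethyl (E)-4-(tert-butyldimethylsilyloxy)-2-methylbut-2-enoate
Product: 18 (E)-4-(tert-butyldimethylsilyloxy)-2-methylbut-2-enoic acid
Conditions: LiOH·H2O, THF/MeOH/H2O, rt; then 1 M HCl to pH 4, 0 °C
Reagents that add atoms: lithium hydroxide [Li+].[OH-]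
Why: Saponification of the ethyl ester with lithium hydroxide at room temperature should leave the primary TBS ether and the alkene geometry untouched.

Step 12
Reactants: 14 methyl 2-O-angeloyl-3,6-dideoxy-3-C-isopropyl-β-D-ribo-hex-5-enopyranoside; 18 (E)-4-(tert-butyldimethylsilyloxy)-2-methylbut-2-enoic acid
Product: 19 methyl 2-O-angeloyl-4-O-[(E)-4-(tert-butyldimethylsilyloxy)-2-methylbut-2-enoyl]-3,6-dideoxy-3-C-isopropyl-β-D-ribo-hex-5-enopyranoside
Conditions: 18, 2,4,6-Cl3C6H2COCl, Et3N, THF, rt; then 14, DMAP, toluene, rt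
Reagents that add atoms: none
Why: Yamaguchi esterification acylates the one remaining hydroxyl under basic conditions that preserve the acid-labile enol ether, and an angelate already in ester form should not be isomerised by DMAP at room temperature.

Step 13
Reactants: 19 methyl 2-O-angeloyl-4-O-[(E)-4-(tert-butyldimethylsilyloxy)-2-methylbut-2-enoyl]-3,6-dideoxy-3-C-isopropyl-β-D-ribo-hex-5-enopyranoside
Product: 21 (2S,3S,4R,5R)-4-(angeloyloxy)-5-hydroxy-3-isopropyl-2-{[(E)-4-(tert-butyldimethylsilyloxy)-2-methylbut-2-enoyl]oxy}cyclohexan-1-one, via acyclic 6-mercurio 5-keto aldehyde 20 (not isolated)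
Conditions: Hg(OCOCF3)2 (5 mol%), acetone/H2O (4:1), rt
Reagents that add atoms: water O
Why: Hg(II) adds to the electron-rich exocyclic enol ether (sugar C5=C6), water attacks C5, and the hemiketal opens to the C5 ketone carrying mercury on C6 while the C1 hemiacetal loses methanol to give aldehyde 20; the mercury enolate then adds to C1 and protonolysis of the mercury alkoxide returns the catalyst. This is the Ferrier carbocyclisation (Ferrier II reaction) in its catalytic mercury(II) trifluoroacetate form, the standard reaction of acylated 6-deoxyhex-5-enopyranosides. The one ring is closed by a 6-(enolendo)-exo-trig aldol, since both carbons of the enolate C5=C6 end up inside the new ring and the aldehyde oxygen outside it. The new carbinol centre (sugar C1) should form mainly trans to the C3 isopropyl group and to the neighbouring angelate (R), steered by a chair-like aldol transition state in which the three existing substituents are fixed; it is erased in step 14, while sugar C2, C3 and C4 pass through unchanged as the all-cis triad. The step needs chemoselective oxymercuration of the enol ether beside two enoate C=C bonds, which their electron-poor trisubstituted character secures, and it must not lose a substituent by E1cB, which the substrate rules out because C3 carries carbon, the ester oxygens sit α (not β) to the two carbonyls, and the only β-leaving group is the new hydroxyl that is removed on purpose afterwards. Near-neutral aqueous acetone at room temperature should also keep the α-acyloxy ketone centre from epimerising and the TBS ether intact.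

Step 14
Reactants: 21 (2S,3S,4R,5R)-4-(angeloyloxy)-5-hydroxy-3-isopropyl-2-{[(E)-4-(tert-butyldimethylsilyloxy)-2-methylbut-2-enoyl]oxy}cyclohexan-1-one
Product: 23 (4S,5S,6S)-4-(angeloyloxy)-5-isopropyl-6-{[(E)-4-(tert-butyldimethylsilyloxy)-2-methylbut-2-enoyl]oxy}cyclohex-2-en-1-one, via β-mesylate 22 (not isolated)
Conditions: MsCl, Et3N, CH2Cl2, 0 °C to rt
Reagents that add atoms: none
Why: Mesylation of the β-hydroxyl followed by triethylamine-induced E1cB elimination through the enolate at C1 should give the conjugated C1=C6 enone, removing the transient carbinol centre while the brief, cold exposure to amine leaves C3–C5 unchanged.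

Step 15
Reactants: 23 (4S,5S,6S)-4-(angeloyloxy)-5-isopropyl-6-{[(E)-4-(tert-butyldimethylsilyloxy)-2-methylbut-2-enoyl]oxy}cyclohex-2-en-1-one
Product: 24 (4S,5S,6S)-4-(angeloyloxy)-2-(hydroxymethyl)-5-isopropyl-6-{[(E)-4-(tert-butyldimethylsilyloxy)-2-methylbut-2-enoyl]oxy}cyclohex-2-en-1-one
Conditions: CH2O (37% aq), imidazole, THF/1 M aq NaHCO3, rt
Reagents that add atoms: formaldehyde C=O
Why: In this Morita–Baylis–Hillman reaction imidazole adds reversibly to C6, the resulting enolate is hydroxymethylated at C1 by formaldehyde and loss of imidazole restores the enone, under near-neutral aqueous conditions that should spare the two hindered conjugated esters; no stereocentre is formed.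

Step 16
Reactants: 24 (4S,5S,6S)-4-(angeloyloxy)-2-(hydroxymethyl)-5-isopropyl-6-{[(E)-4-(tert-butyldimethylsilyloxy)-2-methylbut-2-enoyl]oxy}cyclohex-2-en-1-one
Product: 25 (4S,5S,6S)-4-(angeloyloxy)-6-{[(E)-4-hydroxy-2-methylbut-2-enoyl]oxy}-2-(hydroxymethyl)-5-isopropylcyclohex-2-en-1-one
Conditions: HF·pyridine, pyridine, THF, 0 °C to rt
Reagents that add atoms: none
Why: Buffered HF·pyridine cleaves the primary allylic TBS ether by fluoride-assisted desilylation without touching the esters, the enone or the epimerisable centre next to the ketone.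

Compound list
1 | 1,2:5,6-di-O-isopropylidene-α-D-glucofuranose (diacetone-D-glucose) | CC1(C)OC[C@@H](O1)[C@H]2O[C@@H]3OC(C)(C)O[C@@H]3[C@H]2O | starting material
2 | 1,2:5,6-di-O-isopropylidene-α-D-ribo-hexofuranos-3-ulose | CC1(C)OC[C@@H](O1)[C@H]2O[C@@H]3OC(C)(C)O[C@@H]3C2=O | intermediate
3 | isopropenylmagnesium bromide (THF solution) | CC(=C)[Mg]Br | starting material
4 | 3-C-isopropenyl-1,2:5,6-di-O-isopropylidene-α-D-allofuranose (3-OH α, isopropenyl β) | CC1(C)OC[C@@H](O1)[C@H]2O[C@@H]3OC(C)(C)O[C@@H]3[C@@]2(O)C(C)=C | intermediate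
5 | 3-C-isopropyl-1,2:5,6-di-O-isopropylidene-α-D-allofuranose | CC1(C)OC[C@@H](O1)[C@H]2O[C@@H]3OC(C)(C)O[C@@H]3[C@@]2(O)C(C)C | intermediate
6 | 3-O-(methoxyoxalyl) ester of 5 (not isolated) | CC1(C)OC[C@@H](O1)[C@H]2O[C@@H]3OC(C)(C)O[C@@H]3[C@@]2(OC(=O)C(=O)OC)C(C)C | intermediate
7 | 3-deoxy-3-C-isopropyl-1,2:5,6-di-O-isopropylidene-α-D-allofuranose (isopropyl α, cis to O2) | CC1(C)OC[C@@H](O1)[C@H]2O[C@@H]3OC(C)(C)O[C@@H]3[C@@H]2C(C)C | intermediate
8 | methyl 3-deoxy-3-C-isopropyl-β-D-allopyranoside (not isolated) | O[C@H]1[C@H](OC)O[C@H](CO)[C@@H](O)[C@H]1C(C)C | intermediate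
9 | methyl 4,6-O-[(R)-benzylidene]-3-deoxy-3-C-isopropyl-β-D-allopyranoside | O[C@H]1[C@H](OC)O[C@@H]2CO[C@@H](c3ccccc3)O[C@H]2[C@H]1C(C)C | intermediate
10 | angelic acid, (Z)-2-methylbut-2-enoic acid | C/C=C(/C)C(=O)O | starting material
11 | methyl 2-O-angeloyl-4,6-O-[(R)-benzylidene]-3-deoxy-3-C-isopropyl-β-D-allopyranoside | C/C=C(/C)C(=O)O[C@H]1[C@H](OC)O[C@@H]2CO[C@@H](c3ccccc3)O[C@H]2[C@H]1C(C)C | intermediate
12 | methyl 2-O-angeloyl-3-deoxy-3-C-isopropyl-β-D-allopyranoside | C/C=C(/C)C(=O)O[C@H]1[C@H](OC)O[C@H](CO)[C@@H](O)[C@H]1C(C)C | intermediate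
13 | methyl 2-O-angeloyl-3,6-dideoxy-6-iodo-3-C-isopropyl-β-D-allopyranoside | C/C=C(/C)C(=O)O[C@H]1[C@H](OC)O[C@H](CI)[C@@H](O)[C@H]1C(C)C | intermediate
14 | methyl 2-O-angeloyl-3,6-dideoxy-3-C-isopropyl-β-D-ribo-hex-5-enopyranoside | C/C=C(/C)C(=O)O[C@H]1[C@H](OC)OC(=C)[C@@H](O)[C@H]1C(C)C | intermediate
15 | (tert-butyldimethylsilyloxy)acetaldehyde | O=CCO[Si](C)(C)C(C)(C)C | starting material
16 | ethyl 2-(triphenylphosphoranylidene)propanoate | CCOC(=O)C(C)=P(c1ccccc1)(c1ccccc1)c1ccccc1 | starting material
17 | ethyl (E)-4-(tert-butyldimethylsilyloxy)-2-methylbut-2-enoate | CCOC(=O)/C(C)=C/CO[Si](C)(C)C(C)(C)C | intermediate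
18 | (E)-4-(tert-butyldimethylsilyloxy)-2-methylbut-2-enoic acid | OC(=O)/C(C)=C/CO[Si](C)(C)C(C)(C)C | intermediate
19 | methyl 2-O-angeloyl-4-O-[(E)-4-(tert-butyldimethylsilyloxy)-2-methylbut-2-enoyl]-3,6-dideoxy-3-C-isopropyl-β-D-ribo-hex-5-enopyranoside (precursor of the key step) | C/C=C(/C)C(=O)O[C@H]1[C@H](OC)OC(=C)[C@@H](OC(=O)/C(C)=C/CO[Si](C)(C)C(C)(C)C)[C@H]1C(C)C | intermediate
20 | acyclic 6-(trifluoroacetoxymercurio) 5-keto aldehyde from 19, sugar C2/C3/C4 configurations retained (not isolated) | C/C=C(/C)C(=O)O[C@@H](C=O)[C@H](C(C)C)[C@H](OC(=O)/C(C)=C/CO[Si](C)(C)C(C)(C)C)C(=O)C[Hg]OC(=O)C(F)(F)F | intermediate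
21 | (2S,3S,4R,5R)-4-(angeloyloxy)-5-hydroxy-3-isopropyl-2-{[(E)-4-(tert-butyldimethylsilyloxy)-2-methylbut-2-enoyl]oxy}cyclohexan-1-one; 2-O, 3-isopropyl and 4-O all cis, 5-OH trans to the 4-angelate (product of the key step) | C/C=C(/C)C(=O)O[C@H]1[C@H](O)CC(=O)[C@@H](OC(=O)/C(C)=C/CO[Si](C)(C)C(C)(C)C)[C@H]1C(C)C | intermediate
22 | 5-O-methanesulfonate of 21 (not isolated) | C/C=C(/C)C(=O)O[C@H]1[C@H](OS(C)(=O)=O)CC(=O)[C@@H](OC(=O)/C(C)=C/CO[Si](C)(C)C(C)(C)C)[C@H]1C(C)C | intermediate
23 | (4S,5S,6S)-4-(angeloyloxy)-5-isopropyl-6-{[(E)-4-(tert-butyldimethylsilyloxy)-2-methylbut-2-enoyl]oxy}cyclohex-2-en-1-one (all-cis) | C/C=C(/C)C(=O)O[C@H]1C=CC(=O)[C@@H](OC(=O)/C(C)=C/CO[Si](C)(C)C(C)(C)C)[C@H]1C(C)C | intermediate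
24 | (4S,5S,6S)-4-(angeloyloxy)-2-(hydroxymethyl)-5-isopropyl-6-{[(E)-4-(tert-butyldimethylsilyloxy)-2-methylbut-2-enoyl]oxy}cyclohex-2-en-1-one | C/C=C(/C)C(=O)O[C@H]1C=C(CO)C(=O)[C@@H](OC(=O)/C(C)=C/CO[Si](C)(C)C(C)(C)C)[C@H]1C(C)C | intermediate
25 | (4S,5S,6S)-4-(angeloyloxy)-6-{[(E)-4-hydroxy-2-methylbut-2-enoyl]oxy}-2-(hydroxymethyl)-5-isopropylcyclohex-2-en-1-one, CNP0281432.2 | C/C=C(/C)C(=O)O[C@H]1C=C(CO)C(=O)[C@@H](OC(=O)/C(C)=C/CO)[C@H]1C(C)C | target

Total step count: 16 (14 in the main line, 2 for acid 18).
Longest linear sequence: 14 steps (steps 1–9 and 12–16).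

Steps most likely to fail

Step 5. The acid-equilibrated glycoside mixture may drift towards furanosides, because the pyranoside must carry the isopropyl group axially, and furanosides cannot form the 4,6-acetal. The fallback sets out from 7. Both acetonides are hydrolysed (TFA/H2O, rt) to the free sugar 3-deoxy-3-C-isopropyl-D-allopyranose F1, whose ring forms interconvert quickly. Acetalisation under thermodynamic control (PhCH(OMe)2, CSA, DMF, 50 °C) should drain the equilibrating hemiacetal into 4,6-O-benzylidene-3-deoxy-3-C-isopropyl-D-allopyranose F2. Kinetic anomeric O-alkylation (NaH, 1 equiv, MeI, DMF, 0 °C) then methylates only the more acidic anomeric hydroxyl, the equatorial β-oxide reacting fastest, and the route is rejoined at 9.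

Step 15. Conjugate addition of the amine at the hindered β-carbon may be sluggish, and long exposure to aqueous base invites acyl transfer or epimerisation next to the ketone. The fallback sets out from 23. Pyridine-mediated α-iodination (I2, pyridine, CH2Cl2, 0 °C to rt) gives the 2-iodo enone F3. A Stille coupling with (tributylstannyl)methanol (Pd(PPh3)4 cat., toluene, 80 °C) completes a neutral two-step hydroxymethylation and comes back at 24.

Step 4. Hydrogen transfer may reach the wrong face of the C3 radical, or the tertiary oxalate may eliminate thermally before the chain reduction. The fallback sets out from 5. Dehydration by anti-elimination (SOCl2, pyridine, 0 °C) gives 3-deoxy-3-C-isopropylidene-1,2:5,6-di-O-isopropylidene-α-D-ribo-hexofuranose F4; any 2,3-ene formed alongside converges. Hydrogenation (H2, Pd/C, EtOAc) from the exo face sets the same C3 configuration and returns at 7.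

Further compounds
F1 | step 5 | 3-deoxy-3-C-isopropyl-β-D-allopyranose | O[C@H]1[C@H](O)O[C@H](CO)[C@@H](O)[C@H]1C(C)C
F2 | step 5 | 4,6-O-[(R)-benzylidene]-3-deoxy-3-C-isopropyl-β-D-allopyranose | O[C@H]1[C@H](O)O[C@@H]2CO[C@@H](c3ccccc3)O[C@H]2[C@H]1C(C)C
F3 | step 15 | 2-iodo derivative of enone 23 (iodine on the α-carbon of the enone, ring stereocentres as in 23) | C/C=C(/C)C(=O)O[C@H]1C=C(I)C(=O)[C@@H](OC(=O)/C(C)=C/CO[Si](C)(C)C(C)(C)C)[C@H]1C(C)C
F4 | step 4 | 3-deoxy-3-C-isopropylidene-1,2:5,6-di-O-isopropylidene-α-D-ribo-hexofuranose | CC1(C)OC[C@@H](O1)[C@H]2O[C@@H]3OC(C)(C)O[C@@H]3C2=C(C)C
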